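Numbering used throughout: ring A is C1 (bears the ketone), C2 (OH), C3 (Br), C4 (CH3), C5 (Cl), C6 (OMe); ring B is C1' (bears the ketone), C2' (CHO), C3' (OH), C4' (H), C5' (OH), C6' (prenyl). Ar = 3-bromo-5-chloro-6-methoxy-2-(methoxymethoxy)-4-methylphenyl.

## Analysis of the target

Pestalone G (22) is a benzophenone with two crowded rings: ring A is hexasubstituted and ring B pentasubstituted, so the central carbonyl carries four ortho substituents. There is no stereocentre, and the prenyl alkene ends in two identical methyl groups, so the target poses no stereochemical problem; stereocentres appear only in intermediates and must simply be erased. The sensitive groups are the C2' aldehyde ortho to the ketone (it closes to lactols and phthalides with nucleophiles or base), the prenyl group next to the free C5' hydroxyl (acid gives a chroman; halogens, peracids and quinone oxidants attack it), and the aryl bromide (lost under reductive conditions, with zerovalent palladium or on halogen–lithium exchange). Three things make the synthesis hard. Joining two complete rings through the tetra-ortho-substituted carbonyl is sterically penalised. Bromine at C3 and chlorine at C5 sit in almost equivalent positions, told apart only by whether the neighbouring oxygen is OH (C2) or OMe (C6). Ring B needs formyl, prenyl and two oxygens placed without ambiguity. The route rests on the 1,3-relationship of the C3' and C5' oxygens: ring B is an aromatised cyclohexane-1,3-dione. C4', C5', C6' and the prenyl chain form a methyl ketone unit, and C2', C3' and the formyl carbon form a malonate. Ring B can therefore be grown on a carbonyl that ring A already carries, and the C1–CO–C1' unit never has to be forged between two finished rings.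

## Retrosynthetic reasoning

**End game, 22 back to 19.** The three phenols of 22 are unmasked last from the tris-MOM ether 21, because the free ortho-hydroxy aldehyde and the prenylphenol are the most fragile parts of the molecule. The formyl carbon of 21 is traced to the ester carbon of 19, which is what the annulation leaves at C2'. No reduction stops at the aldehyde while sparing the diaryl ketone with certainty, so both carbonyls are taken down to diol 20 and raised again together by an activated-sulfoxide oxidation. The two ring B phenols of 18 are masked as MOM ethers (19) so that hydride and the oxidant do not meet a free resorcinol and so that one acid treatment ends the synthesis.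

**Aromatisation, 18 back to 15.** Ring B of 18 differs from dione 15 by one C=C bond; retrosynthetically the C1'=C2' bond is saturated. The forward step must dehydrogenate without touching the prenyl alkene. The classical bromine-based aromatisation of dihydroresorcylates is ruled out, because it passes through free halogen and hydrogen halide, which would add to the prenyl group and substitute C4' of the product. The leaving group is therefore placed on C2' under basic conditions by double deprotonation and selenenylation (16), and removed by selenoxide syn-elimination (17) towards the C1' hydrogen. Tautomerisation of both ketones then gives the resorcinol, and the three sp3 centres of 15 disappear.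

**Key disconnection, 15 back to 12 and 13.** The bonds C1'–C2' and C3'–C4' are cut. This is the place to cut because every ring B substituent is then already on a simple partner: dimethyl malonate (13) supplies C2', C3' and the future formyl carbon, and enedione 12 supplies C4', C5', C6', the prenyl chain, C1' and the complete ring A ketone. The gain is that the crowded diaryl ketone is present in 12 as an ordinary aryl vinyl ketone, and the first new bond is made at an unsubstituted CH by a small nucleophile. The forward reaction must add malonate to C1' and not to C6', and must close by Claisen condensation of the methyl ketone onto an ester and not by aldol reaction onto the aryl ketone.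

**Enedione, 12 back to 8 and 11.** The C1'=C6' double bond is cut into arylglyoxal 8 and phosphonate 11. A crossed aldol condensation of the glyoxal with an unsymmetrical methyl alkyl ketone would react at the methyl group under base, and acid catalysis would endanger the prenyl group and the MOM ether. The phosphonate fixes the nucleophilic carbon beyond doubt. Phosphonate 11 comes from 9 and prenyl bromide 10 by alkylation at the carbon between phosphorus and the carbonyl.

**Glyoxal, 8 back to 6.** The aldehyde carbon of 8 is the methyl group of ketone 7, oxidised in one step. The C2 phenol is masked (7 from 6) because a free ortho phenol would add in conjugate fashion to the enedione of 12 and would be ionised in the key step. A MOM ether is stable to all the basic steps and leaves together with those of ring B.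

**Halogen pattern of ring A, 6 back to 1.** Chlorine enters last (6 from 5), when C5 is the only free ring position. The hydroxyl of 5 is released from the dimethoxy compound 4 by a boron Lewis acid, which should cleave the methoxy group squeezed between bromine and the acyl group; this ties the bromine to the free phenol. Bromine enters the symmetrical ketone 3, where both open positions are equivalent. Ketone 3 comes from 1 by lithiation between the two methoxy groups (aryllithium 2) and acylation. Each halogen is thus placed either at equivalent positions or at the last free position, and the only selectivity question is the ether cleavage of 4.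

## Alternatives that were turned down

**Alternative 1: ring A closed last from an open-chain chloro enone.** The disconnection is the C2–C3 bond of ring A in benzophenone A1, leading back to the triacylmethane A2, in which a 2-chloro-3-methylbut-2-enoyl unit, a methyl ester and the complete ring B aroyl group sit on one carbon. In the forward step an excess of a strong amide base would remove a proton from the γ-methyl group of the chloro enone, the carbanion would attack the ester carbon, and the ring would tautomerise to the chlororesorcinol A1. In its favour, chlorine is fixed at C5 by construction, with no regiochemical question at all; on this point it is stronger than the chosen route, which depends on a selective ether cleavage (step 3). Against it: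
- The first equivalent of base deprotonates the tricarbonyl methine of A2, so the ester becomes part of a delocalised anion and is a poor electrophile for the ring closure.
- An α-chloro enone exposed to excess amide base can also undergo substitution or elimination at the chlorine-bearing carbon.
- After A1, bromination must pick C3 of ring A while C4' of ring B, flanked by two alkoxy groups, is at least as nucleophilic.
- One of two ketone-chelated phenols must be methylated, and the one next to chlorine is the more hindered.
- Ring B with acetal, prenyl and two MOM ethers must be complete before this step, which makes the sequence long and linear.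

The chosen route instead finishes ring A on a simple acetophenone, where the regiochemical question is answered early on cheap material, and builds ring B from a commercial nucleophile.

**Alternative 2: ring B by Diels–Alder reaction on a ring A alkynoate.** The bonds C1'–C6' and C2'–C3' are cut, giving the alkynoate A4 and the bis(silyloxy)diene A5. A thermal [4+2] cycloaddition followed by loss of an alcohol and the silyl groups would give the resorcylate A3. In its favour, ring B is formed directly at the aromatic oxidation level with the ester at C2', so no dehydrogenation is needed; on this point it is stronger than the chosen route, whose step 10 is a risk of its own. Against it: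
- The C1'–C6' bond must form between the diene terminus that carries the prenyl CH2 and the alkyne carbon that carries a bulky silyloxy benzyl group bearing the hexasubstituted ring A.
- Terminally substituted dienes of this kind react sluggishly with ynoates, and heating favours silyl transfer, open-chain conjugate addition, or isomerisation of the doubly allylic CH2 of A5.
- A3 still has the benzylic carbon at the carbinol level, so desilylation and oxidation to the hindered ketone must follow, in addition to the ester-to-aldehyde change.
- A4 needs a hexasubstituted ring A benzaldehyde and an alkynylation, so the step count is not lower.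

The chosen route makes its first bond at an unsubstituted CH and its second intramolecularly, so it depends less on overcoming steric compression in a cycloaddition.

**Alternative 3: ring B by photochemical benzannulation of a diazo ketone.** The bonds C1'–C2', C2'–C3', C4'–C5' and C5'–C6' are formed in one operation from the diazo ketone A7 and the silyloxyalkyne A8. On irradiation A7 would lose nitrogen and undergo Wolff rearrangement; the vinylketene would add A8; four-electron ring opening and six-electron ring closure would give the resorcylate A6. In its favour, it is convergent and regiospecific, and A6 arrives aromatic, with the ketone at the right oxidation level and the two ring B oxygens already differentiated; in these respects it is stronger than the chosen route. Against it: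
- Wolff rearrangement of a 2-diazo-1,3-dicarbonyl compound is inefficient and competes with carbene insertion and cyclopropanation, and the prenyl alkene is placed to trap both the carbene and the ketene intramolecularly.
- The aryl C–Br bond and the aryl ketone chromophore are themselves photolabile.
- A7 is an acyl-substituted enone that needs chemistry as long as that leading to enedione 12, plus acylation and diazo transfer, and A8 is a sensitive reagent that needs its own preparation.

The chosen route uses only thermal, ionic chemistry with inexpensive reagents and carries ring A through unchanged.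

Key step: step 9

Remark: 14, 15, 16 and 17 are drawn in their keto forms; each is expected as a mixture of diastereomers and enol tautomers, all of which converge on 18.

## Steps

Step 1
Reactants: 1 3,5-dimethoxytoluene
Product: 3 1-(2,6-dimethoxy-4-methylphenyl)ethanone, via aryllithium 2 (not isolated)
Conditions: n-BuLi, THF, 0 °C to rt; N-methoxy-N-methylacetamide, −78 °C to rt; 1 M HCl
Reagents that add atoms: N-methoxy-N-methylacetamide, CC(=O)N(C)OC
Why: Directed ortho-lithiation takes place at the carbon flanked by both methoxy groups, and acylation of the aryllithium with the Weinreb amide stops at the ketone because the chelated tetrahedral adduct survives until work-up.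

Step 2
Reactants: 3 1-(2,6-dimethoxy-4-methylphenyl)ethanone
Product: 4 1-(3-bromo-2,6-dimethoxy-4-methylphenyl)ethanone
Conditions: NBS (1.0 equiv), MeCN, 0 °C to rt, dark
Reagents that add atoms: N-bromosuccinimide, O=C1CCC(=O)N1Br
Why: Electrophilic aromatic bromination; the two open positions of the symmetrical ring are equivalent and activated by OMe and CH3, and one equivalent of reagent should stop at the monobromide because the first bromine deactivates the ring.

Step 3
Reactants: 4 1-(3-bromo-2,6-dimethoxy-4-methylphenyl)ethanone
Product: 5 1-(3-bromo-2-hydroxy-6-methoxy-4-methylphenyl)ethanone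
Conditions: BCl3 (1.2 equiv), CH2Cl2, −78 to 0 °C; H2O
Reagents that add atoms: none
Why: Chelation-directed Lewis-acid ether cleavage: BCl3 binds the ketone oxygen and cleaves an ortho methoxy group through a six-membered boron chelate. The C2 methoxy group, twisted out of the ring plane by bromine and the acyl group, is the more basic and more strained and should be cleaved in preference to the C6 methoxy group; the chelate then shuts off a second cleavage.

Step 4
Reactants: 5 1-(3-bromo-2-hydroxy-6-methoxy-4-methylphenyl)ethanone
Product: 6 1-(3-bromo-5-chloro-2-hydroxy-6-methoxy-4-methylphenyl)ethanone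
Conditions: NCS (1.05 equiv), DMF, rt to 50 °C, dark
Reagents that add atoms: N-chlorosuccinimide, O=C1CCC(=O)N1Cl
Why: Electrophilic aromatic chlorination at C5, the only unsubstituted ring position, which is para to the phenol and ortho to OMe and CH3; no regiochemical choice remains.

Step 5
Reactants: 6 1-(3-bromo-5-chloro-2-hydroxy-6-methoxy-4-methylphenyl)ethanone
Product: 7 1-[3-bromo-5-chloro-6-methoxy-2-(methoxymethoxy)-4-methylphenyl]ethanone
Conditions: NaH (1.1 equiv), DMF, 0 °C; MOMCl, 0 °C to rt
Reagents that add atoms: chloromethyl methyl ether, COCCl
Why: O-Alkylation of the sodium phenoxide (Williamson-type MOM ether formation); the phenol is far more acidic than the methyl ketone, so one equivalent of NaH ionises it alone, and the naked phenoxide in DMF overcomes the hindrance from bromine and the acyl group.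

Step 6
Reactants: 7 1-[3-bromo-5-chloro-6-methoxy-2-(methoxymethoxy)-4-methylphenyl]ethanone
Product: 8 2-[3-bromo-5-chloro-6-methoxy-2-(methoxymethoxy)-4-methylphenyl]-2-oxoacetaldehyde
Conditions: SeO2 (1.5 equiv), 1,4-dioxane–H2O (20:1), 90 °C; azeotropic drying with toluene
Reagents that add atoms: selenium dioxide, O=[Se]=O
Why: Riley oxidation of an aryl methyl ketone to the arylglyoxal, which also works for di-ortho-substituted aryl ketones; the ring methyl group is not activated enough to react, and the hydrate first obtained is dehydrated to the free aldehyde before use.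

Step 7
Reactants: 9 dimethyl (2-oxopropyl)phosphonate; 10 1-bromo-3-methylbut-2-ene
Product: 11 dimethyl (6-methyl-2-oxohept-5-en-3-yl)phosphonate (racemic)
Conditions: NaH (1.05 equiv), THF, 0 °C; 10 (1.0 equiv), 0 °C to rt
Reagents that add atoms: none
Why: C-Alkylation of a β-ketophosphonate anion at the carbon between phosphorus and carbonyl with a reactive allylic bromide; one equivalent of each keeps dialkylation low, and the stereocentre formed is lost in the next step.

Step 8
Reactants: 8 2-Ar-2-oxoacetaldehyde; 11 dimethyl (6-methyl-2-oxohept-5-en-3-yl)phosphonate
Product: 12 (E)-1-Ar-3-(3-methylbut-2-enyl)pent-2-ene-1,4-dione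
Conditions: 11, NaH (1.0 equiv), THF, 0 °C; 8 (1.1 equiv), −78 to 0 °C
Reagents that add atoms: none
Why: Horner–Wadsworth–Emmons olefination; the aldehyde of the glyoxal is far more electrophilic than its hindered ketone, and the phosphonate defines C6' as the carbon that carries both the prenyl and the acetyl group. The (E) isomer (aroyl trans to acetyl) is expected to dominate, but either geometry serves in step 9; a slight excess of 8 leaves no phosphonate anion to add to the product.

Step 9
Reactants: 12 (E)-1-Ar-3-(3-methylbut-2-enyl)pent-2-ene-1,4-dione; 13 dimethyl malonate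
Product: 15 methyl 2-(ArCO)-3-(3-methylbut-2-enyl)-4,6-dioxocyclohexane-1-carboxylate (diastereomer mixture), via Michael adduct 14 (not isolated)
Conditions: 13 (1.2 equiv), NaOMe (0.1 equiv), MeOH–THF, 0 °C; then NaOMe (2.2 equiv), MeOH, 60 °C; cold 1 M HCl to pH 3–4
Reagents that add atoms: none
Why: This is a Michael–Claisen annulation, the standard way from enones and malonates to cyclohexane-1,3-diones, applied here to an ene-1,4-dione. With catalytic NaOMe the anion of 13 adds to C1' of 12, the only unsubstituted alkene carbon, which gives the enolate of the methyl ketone and, after proton transfer, adduct 14 with the new C1'–C2' bond. Attack at C6' would create a quaternary centre beside the aroyl group and is disfavoured, and keeping the base catalytic in this stage limits deprotonation of the doubly allylic CH2 of 12. With excess NaOMe at 60 °C the methyl ketone enolate carbon C4' attacks a malonate ester carbon (C3') in a 6-exo-trig Claisen closure; methoxide leaves and the new 1,3-dione is deprotonated at once, which makes the ring closure irreversible. The competing five-ring aldol reaction of the 1,4-diketone onto the aryl ketone is reversible and is held back by the OMe and OMOM groups that flank and twist that carbonyl, and closures from the other enolates would give four-membered rings. The new stereocentres C1', C2' and C6' are all epimerisable under the conditions, so a thermodynamic mixture is expected and no control is needed, because step 10 removes them. The MOM ether, both halogens and the prenyl alkene are inert to methoxide.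

Step 10
Reactants: 15 methyl 2-(ArCO)-3-(3-methylbut-2-enyl)-4,6-dioxocyclohexane-1-carboxylate
Product: 18 methyl 2-(ArCO)-4,6-dihydroxy-3-(3-methylbut-2-enyl)benzoate, via C2' phenylselenide 16 (not isolated), via selenoxide 17 (not isolated)
Conditions: LiN(i-Pr)2 (2.3 equiv), THF, −78 to −40 °C; PhSeBr (1.05 equiv), −78 °C; AcOH; 30% H2O2, pyridine, 0 °C to rt
Reagents that add atoms: none
Why: α-Selenenylation followed by selenoxide syn-elimination: the first equivalent of base ionises the 1,3-dione, the second removes the C2' hydrogen (α to the ester), and the more reactive C2' carbanion takes up selenium trans to the aroyl group, that is cis to the C1' hydrogen. Oxidation gives the selenoxide, which eliminates towards C1' at or below rt, and the resulting enedione tautomerises to the resorcinol. The sequence stays basic or buffered and never generates free halogen or strong acid, so the prenyl alkene and C4' are left alone.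

Step 11
Reactants: 18 methyl 2-(ArCO)-4,6-dihydroxy-3-(3-methylbut-2-enyl)benzoate
Product: 19 methyl 2-(ArCO)-4,6-bis(methoxymethoxy)-3-(3-methylbut-2-enyl)benzoate
Conditions: NaH (2.5 equiv), DMF, 0 °C; MOMCl (3 equiv), 0 °C to rt
Reagents that add atoms: chloromethyl methyl ether, COCCl
Why: MOM ether formation from both sodium phenoxides; NaH in DMF is used because the C3' hydroxyl is hydrogen-bonded to the ester and reacts sluggishly with amine bases.

Step 12
Reactants: 19 methyl 2-(ArCO)-4,6-bis(methoxymethoxy)-3-(3-methylbut-2-enyl)benzoate
Product: 20 Ar[2-(hydroxymethyl)-3,5-bis(methoxymethoxy)-6-(3-methylbut-2-enyl)phenyl]methanol (racemic)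
Conditions: LiAlH4 (3 equiv), THF, 0 °C to rt; H2O, 15% NaOH, H2O
Reagents that add atoms: none
Why: Hydride reduction of ester and ketone; any phthalide formed when the benzhydrol alkoxide attacks the ester is reduced on to the same diol, and the aryl bromide is inert to LiAlH4 at or below rt. Should part of the hindered ketone survive, the keto alcohol converges on 21 in step 13; the new stereocentre is removed there in any case.

Step 13
Reactants: 20 Ar[2-(hydroxymethyl)-3,5-bis(methoxymethoxy)-6-(3-methylbut-2-enyl)phenyl]methanol
Product: 21 2-(ArCO)-4,6-bis(methoxymethoxy)-3-(3-methylbut-2-enyl)benzaldehyde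
Conditions: (COCl)2 (3 equiv), DMSO (6 equiv), CH2Cl2, −78 °C; Et3N (10 equiv), −78 to 0 °C
Reagents that add atoms: none
Why: Swern oxidation; both hydroxyl groups are converted into alkoxysulfonium ions before base is added, so ketone and aldehyde are released together and no hydroxy aldehyde remains to close to a lactol. The conditions leave the prenyl alkene, the MOM ethers and the aryl bromide untouched.

Step 14
Reactants: 21 2-(ArCO)-4,6-bis(methoxymethoxy)-3-(3-methylbut-2-enyl)benzaldehyde
Product: 22 pestalone G, 2-(3-bromo-5-chloro-2-hydroxy-6-methoxy-4-methylbenzoyl)-4,6-dihydroxy-3-(3-methylbut-2-enyl)benzaldehyde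
Conditions: 3 M HCl (aq.), MeOH–THF, rt
Reagents that add atoms: none
Why: Acid hydrolysis of the three aryl MOM acetals; dilute acid at rt is the usual way to unmask prenylated phenols without chroman formation, and the methyl ether, both halogens and both carbonyl groups are stable to it.

## Compound list

1 | 3,5-dimethoxytoluene | COc1cc(C)cc(OC)c1 | starting material
2 | (2,6-dimethoxy-4-methylphenyl)lithium | [Li]c1c(OC)cc(C)cc1OC | intermediate (not isolated)
3 | 1-(2,6-dimethoxy-4-methylphenyl)ethanone | CC(=O)c1c(OC)cc(C)cc1OC | intermediate
4 | 1-(3-bromo-2,6-dimethoxy-4-methylphenyl)ethanone | CC(=O)c1c(OC)cc(C)c(Br)c1OC | intermediate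
5 | 1-(3-bromo-2-hydroxy-6-methoxy-4-methylphenyl)ethanone | CC(=O)c1c(OC)cc(C)c(Br)c1O | intermediate
6 | 1-(3-bromo-5-chloro-2-hydroxy-6-methoxy-4-methylphenyl)ethanone | CC(=O)c1c(OC)c(Cl)c(C)c(Br)c1O | intermediate
7 | 1-[3-bromo-5-chloro-6-methoxy-2-(methoxymethoxy)-4-methylphenyl]ethanone | CC(=O)c1c(OC)c(Cl)c(C)c(Br)c1OCOC | intermediate
8 | 2-[3-bromo-5-chloro-6-methoxy-2-(methoxymethoxy)-4-methylphenyl]-2-oxoacetaldehyde | O=CC(=O)c1c(OC)c(Cl)c(C)c(Br)c1OCOC | intermediate
9 | dimethyl (2-oxopropyl)phosphonate | COP(=O)(OC)CC(C)=O | starting material
10 | 1-bromo-3-methylbut-2-ene | CC(C)=CCBr | starting material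
11 | dimethyl (6-methyl-2-oxohept-5-en-3-yl)phosphonate (racemic) | COP(=O)(OC)C(CC=C(C)C)C(C)=O | intermediate
12 | (E)-1-[3-bromo-5-chloro-6-methoxy-2-(methoxymethoxy)-4-methylphenyl]-3-(3-methylbut-2-enyl)pent-2-ene-1,4-dione | CC(=O)/C(CC=C(C)C)=C/C(=O)c1c(OC)c(Cl)c(C)c(Br)c1OCOC | intermediate
13 | dimethyl malonate | COC(=O)CC(=O)OC | starting material
14 | dimethyl 2-{3-acetyl-1-[3-bromo-5-chloro-6-methoxy-2-(methoxymethoxy)-4-methylphenyl]-6-methyl-1-oxohept-5-en-2-yl}propanedioate (diastereomer mixture) | COC(=O)C(C(=O)OC)C(C(=O)c1c(OC)c(Cl)c(C)c(Br)c1OCOC)C(CC=C(C)C)C(C)=O | intermediate (not isolated)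
15 | methyl 2-[3-bromo-5-chloro-6-methoxy-2-(methoxymethoxy)-4-methylbenzoyl]-3-(3-methylbut-2-enyl)-4,6-dioxocyclohexane-1-carboxylate (diastereomer mixture) | COC(=O)C1C(=O)CC(=O)C(CC=C(C)C)C1C(=O)c1c(OC)c(Cl)c(C)c(Br)c1OCOC | intermediate
16 | methyl 2-[3-bromo-5-chloro-6-methoxy-2-(methoxymethoxy)-4-methylbenzoyl]-3-(3-methylbut-2-enyl)-4,6-dioxo-1-(phenylselanyl)cyclohexane-1-carboxylate (diastereomer mixture) | COC(=O)C1([Se]c2ccccc2)C(=O)CC(=O)C(CC=C(C)C)C1C(=O)c1c(OC)c(Cl)c(C)c(Br)c1OCOC | intermediate (not isolated)
17 | methyl 2-[3-bromo-5-chloro-6-methoxy-2-(methoxymethoxy)-4-methylbenzoyl]-3-(3-methylbut-2-enyl)-4,6-dioxo-1-(phenylseleninyl)cyclohexane-1-carboxylate (diastereomer mixture) | COC(=O)C1([Se](=O)c2ccccc2)C(=O)CC(=O)C(CC=C(C)C)C1C(=O)c1c(OC)c(Cl)c(C)c(Br)c1OCOC | intermediate (not isolated)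
18 | methyl 2-[3-bromo-5-chloro-6-methoxy-2-(methoxymethoxy)-4-methylbenzoyl]-4,6-dihydroxy-3-(3-methylbut-2-enyl)benzoate | COC(=O)c1c(O)cc(O)c(CC=C(C)C)c1C(=O)c1c(OC)c(Cl)c(C)c(Br)c1OCOC | intermediate
19 | methyl 2-[3-bromo-5-chloro-6-methoxy-2-(methoxymethoxy)-4-methylbenzoyl]-4,6-bis(methoxymethoxy)-3-(3-methylbut-2-enyl)benzoate | COC(=O)c1c(OCOC)cc(OCOC)c(CC=C(C)C)c1C(=O)c1c(OC)c(Cl)c(C)c(Br)c1OCOC | intermediate
20 | [3-bromo-5-chloro-6-methoxy-2-(methoxymethoxy)-4-methylphenyl][2-(hydroxymethyl)-3,5-bis(methoxymethoxy)-6-(3-methylbut-2-enyl)phenyl]methanol (racemic) | OCc1c(OCOC)cc(OCOC)c(CC=C(C)C)c1C(O)c1c(OC)c(Cl)c(C)c(Br)c1OCOC | intermediate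
21 | 2-[3-bromo-5-chloro-6-methoxy-2-(methoxymethoxy)-4-methylbenzoyl]-4,6-bis(methoxymethoxy)-3-(3-methylbut-2-enyl)benzaldehyde | O=Cc1c(OCOC)cc(OCOC)c(CC=C(C)C)c1C(=O)c1c(OC)c(Cl)c(C)c(Br)c1OCOC | intermediate
22 | pestalone G, 2-(3-bromo-5-chloro-2-hydroxy-6-methoxy-4-methylbenzoyl)-4,6-dihydroxy-3-(3-methylbut-2-enyl)benzaldehyde | COc1c(Cl)c(C)c(Br)c(O)c1C(=O)c1c(C=O)c(O)cc(O)c1CC=C(C)C | target

## Step count and least certain steps

Total: 14 steps. Longest linear sequence: 13 steps (steps 1–6 and 8–14); step 7 is the only step off the main line.

**Step 9 (key step).** The most likely failure is that alkoxide removes a proton from the doubly allylic CH2 of enedione 12, so that the double bond migrates into conjugation with the prenyl alkene or the enedione oligomerises before malonate adds. The second risk is aldol closure of the 1,4-diketone to a cyclopentenone once the adduct has formed. The fallback keeps the enedione away from base by making the C1'–C6' bond instead of the C1'–C2' bond in the conjugate addition. It sets out from glyoxal 8 and malonate 13: Knoevenagel condensation (piperidinium acetate, toluene, molecular sieves) should give dimethyl 2-(2-Ar-2-oxoethylidene)propanedioate F1. Commercial 6-methylhept-5-en-2-one F2 is converted under equilibrating conditions (Me3SiI, (Me3Si)2NH) into its more substituted silyl enol ether, trimethyl[(6-methylhepta-2,5-dien-2-yl)oxy]silane F3. A Mukaiyama–Michael addition of F3 to F1 (catalytic Sc(OTf)3, CH2Cl2, −78 °C) then gives 14 after desilylating work-up. Isolated 14 is closed with NaOMe in MeOH, and the route is rejoined at 15.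

**Step 10.** If the second deprotonation is incomplete, selenium enters at the central dione carbon C4', which has no β-hydrogen to eliminate. Peroxyseleninic acid formed from the by-product can also epoxidise the prenyl alkene. The fallback sets out from 15 and aromatises a silyl dienol ether instead: t-BuMe2SiOTf and Et3N should give methyl 2-(ArCO)-4,6-bis(tert-butyldimethylsilyloxy)-3-(3-methylbut-2-enyl)cyclohexa-3,5-diene-1-carboxylate F4 (one regioisomer drawn). DDQ at 0 °C dehydrogenates this cyclohexadiene to methyl 2-(ArCO)-4,6-bis(tert-butyldimethylsilyloxy)-3-(3-methylbut-2-enyl)benzoate F5; with both phenols silylated, oxidative chromene formation is blocked. Bu4NF then releases the phenols, and the route is rejoined at 18.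

**Step 13.** If the primary alcohol is oxidised first, the hindered benzhydrol can add to the new aldehyde; the lactol is then oxidised on to a 3-arylphthalide. The activated benzhydrol can also ionise and be lost as a chloride. The fallback sets out from 20 and oxidises the two carbons one after the other. Selective silylation of the primary hydroxyl (t-BuMe2SiCl, imidazole) gives the silyl ether Ar[2-(tert-butyldimethylsilyloxymethyl)-3,5-bis(methoxymethoxy)-6-(3-methylbut-2-enyl)phenyl]methanol F6. Dess–Martin periodinane buffered with NaHCO3 gives the ketone Ar[2-(tert-butyldimethylsilyloxymethyl)-3,5-bis(methoxymethoxy)-6-(3-methylbut-2-enyl)phenyl]methanone F7. Bu4NF gives the keto alcohol Ar[2-(hydroxymethyl)-3,5-bis(methoxymethoxy)-6-(3-methylbut-2-enyl)phenyl]methanone F8, whose cyclic hemiketal cannot be oxidised to a lactone. A second Dess–Martin oxidation gives the aldehyde, and the route is rejoined at 21.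

**Step 3.** The boron reagent may cleave the C6 methoxy group instead of the C2 methoxy group, or both, and the bromine would then sit next to the wrong oxygen. The fallback reverses the order of events and sets out from the symmetrical ketone 3. BCl3 gives 1-(2-hydroxy-6-methoxy-4-methylphenyl)ethanone F9, with no selectivity question. Chlorination para to the phenol (NCS, or SO2Cl2 in Et2O at 0 °C) gives 1-(3-chloro-6-hydroxy-2-methoxy-4-methylphenyl)ethanone F10, which is purified from any ortho isomer at this stage. NBS then brominates the last free position, and the route is rejoined at 6.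

**Step 6.** Hot aqueous selenous acid may hydrolyse the MOM ether, and the glyoxal may be oxidised further to the arylglyoxylic acid. The fallback avoids acid and sets out from 7. Condensation with N,N-dimethylformamide dimethyl acetal (neat, 110 °C) gives the enaminone (E)-1-Ar-3-(dimethylamino)prop-2-en-1-one F11. Cleavage of its C=C bond with singlet oxygen (O2, rose bengal, visible light, CH2Cl2, −78 °C) gives the glyoxal, and the route is rejoined at 8.

## Further compounds

F1 | step 9 | dimethyl 2-{2-[3-bromo-5-chloro-6-methoxy-2-(methoxymethoxy)-4-methylphenyl]-2-oxoethylidene}propanedioate | COC(=O)C(C(=O)OC)=CC(=O)c1c(OC)c(Cl)c(C)c(Br)c1OCOC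
F2 | step 9 | 6-methylhept-5-en-2-one | CC(=O)CCC=C(C)C
F3 | step 9 | trimethyl[(6-methylhepta-2,5-dien-2-yl)oxy]silane (E/Z mixture) | CC(O[Si](C)(C)C)=CCC=C(C)C
F4 | step 10 | methyl 2-[3-bromo-5-chloro-6-methoxy-2-(methoxymethoxy)-4-methylbenzoyl]-4,6-bis(tert-butyldimethylsilyloxy)-3-(3-methylbut-2-enyl)cyclohexa-3,5-diene-1-carboxylate (diastereomer mixture) | COC(=O)C1C(O[Si](C)(C)C(C)(C)C)=CC(O[Si](C)(C)C(C)(C)C)=C(CC=C(C)C)C1C(=O)c1c(OC)c(Cl)c(C)c(Br)c1OCOC
F5 | step 10 | methyl 2-[3-bromo-5-chloro-6-methoxy-2-(methoxymethoxy)-4-methylbenzoyl]-4,6-bis(tert-butyldimethylsilyloxy)-3-(3-methylbut-2-enyl)benzoate | COC(=O)c1c(O[Si](C)(C)C(C)(C)C)cc(O[Si](C)(C)C(C)(C)C)c(CC=C(C)C)c1C(=O)c1c(OC)c(Cl)c(C)c(Br)c1OCOC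
F6 | step 13 | [3-bromo-5-chloro-6-methoxy-2-(methoxymethoxy)-4-methylphenyl][2-(tert-butyldimethylsilyloxymethyl)-3,5-bis(methoxymethoxy)-6-(3-methylbut-2-enyl)phenyl]methanol (racemic) | CC(C)(C)[Si](C)(C)OCc1c(OCOC)cc(OCOC)c(CC=C(C)C)c1C(O)c1c(OC)c(Cl)c(C)c(Br)c1OCOC
F7 | step 13 | [3-bromo-5-chloro-6-methoxy-2-(methoxymethoxy)-4-methylphenyl][2-(tert-butyldimethylsilyloxymethyl)-3,5-bis(methoxymethoxy)-6-(3-methylbut-2-enyl)phenyl]methanone | CC(C)(C)[Si](C)(C)OCc1c(OCOC)cc(OCOC)c(CC=C(C)C)c1C(=O)c1c(OC)c(Cl)c(C)c(Br)c1OCOC
F8 | step 13 | [3-bromo-5-chloro-6-methoxy-2-(methoxymethoxy)-4-methylphenyl][2-(hydroxymethyl)-3,5-bis(methoxymethoxy)-6-(3-methylbut-2-enyl)phenyl]methanone | OCc1c(OCOC)cc(OCOC)c(CC=C(C)C)c1C(=O)c1c(OC)c(Cl)c(C)c(Br)c1OCOC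
F9 | step 3 | 1-(2-hydroxy-6-methoxy-4-methylphenyl)ethanone | CC(=O)c1c(OC)cc(C)cc1O
F10 | step 3 | 1-(3-chloro-6-hydroxy-2-methoxy-4-methylphenyl)ethanone | CC(=O)c1c(OC)c(Cl)c(C)cc1O
F11 | step 6 | (E)-1-[3-bromo-5-chloro-6-methoxy-2-(methoxymethoxy)-4-methylphenyl]-3-(dimethylamino)prop-2-en-1-one | CN(C)/C=C/C(=O)c1c(OC)c(Cl)c(C)c(Br)c1OCOC
A1 | alternative 1 | (3-chloro-2,6-dihydroxy-4-methylphenyl)[2-(dimethoxymethyl)-3,5-bis(methoxymethoxy)-6-(3-methylbut-2-enyl)phenyl]methanone | Cc1cc(O)c(C(=O)c2c(C(OC)OC)c(OCOC)cc(OCOC)c2CC=C(C)C)c(O)c1Cl
A2 | alternative 1 | methyl 4-chloro-2-[2-(dimethoxymethyl)-3,5-bis(methoxymethoxy)-6-(3-methylbut-2-enyl)benzoyl]-5-methyl-3-oxohex-4-enoate (racemic) | COC(=O)C(C(=O)C(Cl)=C(C)C)C(=O)c1c(C(OC)OC)c(OCOC)cc(OCOC)c1CC=C(C)C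
A3 | alternative 2 | methyl 2-{[3-bromo-5-chloro-6-methoxy-2-(methoxymethoxy)-4-methylphenyl](tert-butyldimethylsilyloxy)methyl}-4,6-dihydroxy-3-(3-methylbut-2-enyl)benzoate (racemic) | COC(=O)c1c(O)cc(O)c(CC=C(C)C)c1C(O[Si](C)(C)C(C)(C)C)c1c(OC)c(Cl)c(C)c(Br)c1OCOC
A4 | alternative 2 | methyl 4-[3-bromo-5-chloro-6-methoxy-2-(methoxymethoxy)-4-methylphenyl]-4-(tert-butyldimethylsilyloxy)but-2-ynoate (racemic) | COC(=O)C#CC(O[Si](C)(C)C(C)(C)C)c1c(OC)c(Cl)c(C)c(Br)c1OCOC
A5 | alternative 2 | 1-methoxy-7-methyl-1,3-bis(trimethylsilyloxy)octa-1,3,6-triene | COC(O[Si](C)(C)C)=CC(O[Si](C)(C)C)=CCC=C(C)C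
A6 | alternative 3 | methyl 2-[3-bromo-5-chloro-6-methoxy-2-(methoxymethoxy)-4-methylbenzoyl]-4-hydroxy-3-(3-methylbut-2-enyl)-6-(triisopropylsilyloxy)benzoate | COC(=O)c1c(O[Si](C(C)C)(C(C)C)C(C)C)cc(O)c(CC=C(C)C)c1C(=O)c1c(OC)c(Cl)c(C)c(Br)c1OCOC
A7 | alternative 3 | methyl 4-[3-bromo-5-chloro-6-methoxy-2-(methoxymethoxy)-4-methylbenzoyl]-2-diazo-8-methyl-3-oxonona-4,7-dienoate | COC(=O)C(=[N+]=[N-])C(=O)C(=CCC=C(C)C)C(=O)c1c(OC)c(Cl)c(C)c(Br)c1OCOC
A8 | alternative 3 | ethynyloxy(triisopropyl)silane | C#CO[Si](C(C)C)(C(C)C)C(C)C
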